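## Analysis of the target

Target 16 is a depside: two benzene rings joined only by an aryl ester, with no further ring, no stereocentre and no stereogenic double bond. Ring A is the acyl ring, numbered from its carbonyl-bearing carbon C1, and carries a free hydroxyl at C2, a methoxy group at C4 and a propyl chain at C6. Ring B is the benzoic acid ring, numbered from its carboxyl-bearing carbon C1, and carries a methoxy group at C2, the depside oxygen at C4 and a pentyl chain at C6. The sensitive groups are the aryl ester (cleaved or transferred by hydroxide, alkoxide and amines), the electron-rich, doubly ortho-substituted ring B acid (liable to lose carbon dioxide in hot acid) and the ring A phenol. Three things make the synthesis hard. Each ring is a resorcinol with one oxygen methylated and the other not. The ester joins a phenol to a benzoic acid whose carbonyl carbon is screened by the C2 oxygen and the C6 propyl group. All protecting groups must come off without a nucleophile touching the depside link. The strategy rests on ring B C4: it is meta to both the C2 methoxy and the C6 pentyl group, so its C–H bond is the only one on ring B without an ortho neighbour and can be borylated under steric control. The C4–B bond is then exchanged for the C4–O bond by the ring A carboxylate oxygen, which lies outside the screen around the ring A carbonyl carbon.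

## Retrosynthetic reasoning

Target 16 is traced back to the doubly protected depside 15, which carries a methoxymethyl ether on the ring A C2 oxygen and a tert-butyl ester on the ring B carboxyl. Both groups leave by alkyl–oxygen cleavage in anhydrous acid. No base or nucleophile is needed, so the aryl ester is not endangered and the hindered ring B carboxyl is never attacked at carbon. One operation ends the synthesis.

Depside 15 is cut between the ester oxygen and ring B C4, not at the usual acyl carbon–oxygen bond. This gives the ring A acid 6 and the ring B boronic acid 14. Acyl transfer would need attack at the screened carbonyl carbon of ring A and a ring B phenol whose two oxygens had been told apart. The chosen cut asks only that the carboxylate oxygen of 6 and the unhindered C4 of 14 meet on copper in an oxidative Chan–Lam coupling. The forward step must favour carboxylate O-arylation over loss of boron and over arylation of other oxygen nucleophiles, which is why the C2 hydroxyl of 6 is capped.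

Boronic acid 14 comes from its pinacol ester 13 by oxidative removal of the diol. Ester 13 is cut at the C4–B bond, giving arene 11 and diboron reagent 12. The forward reaction is an iridium-catalysed C–H borylation, which selects the one ring position with no ortho substituent. Ring B therefore never has a second oxygen to differentiate: its C4 oxygen arrives from ring A in the coupling.

Arene 11 is the tert-butyl ester of acid 10, cut at the oxygen–alkyl bond, so the ester is made by O-alkylation and the hindered carbonyl is not involved. Acid 10 is cut between the first and second carbon of the pentyl chain, giving 2-methoxy-6-methylbenzoic acid 7 and 1-bromobutane 8. The forward reaction is alkylation of the laterally lithiated dianion 9, which uses the carboxylate already present to acidify the ortho methyl group.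

Acid 6 is taken back to aldehyde 5 by a change of oxidation state, and 5 to phenol 4 by removing the acetal ether. Phenol 4 is cut at the C4 oxygen–methyl bond to give diol 3. There the two hydroxyls differ sharply, because the C2 hydroxyl is hydrogen-bonded to the aldehyde and the C4 hydroxyl is free and more acidic. Diol 3 is cut between ring A C1 and the formyl carbon, giving 5-propylresorcinol 1. The forward formylation must go ortho to one hydroxyl and para to the other, which is the normal course for 5-alkylresorcinols; it passes through iminium salt 2.

## Alternatives that were turned down

Alternative 1: Ring B is cut at C1–C2 and C5–C6 and is built last, around an ester that already exists.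
- Pieces: the dienyl ester A1 (4,4-dimethoxybuta-1,3-dien-2-yl 2-(benzyloxy)-4-methoxy-6-propylbenzoate), a ketene acetal diene acylated at its C2 oxygen by the ring A acid, and the alkynoate A2 (benzyl oct-2-ynoate).
- Forward key step: heating A1 with A2 should give a [4+2] adduct in which the acetal carbon of A1 has bonded to the ester-bearing alkyne carbon and the methylene terminus to the pentyl-bearing one. Loss of one methoxy group from the acetal carbon, with a hydrogen from the former methylene, aromatizes ring B to the dibenzyl depside A3 (benzyl 4-{[2-(benzyloxy)-4-methoxy-6-propylbenzoyl]oxy}-2-methoxy-6-pentylbenzoate).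
- For: the polarisation of both partners matches the required regiochemistry. The three oxygen functions of ring B arrive already distinct, so no resorcinol is differentiated. A3 is unmasked by hydrogenolysis under neutral conditions, which is gentler on the ring B acid than the acid end game chosen here; on this point the alternative is stronger.
- Against: A1 can only be made by O-acylating a β-dicarbonyl enolate with an activated ring A acid, so the hindered acyl transfer is not avoided, only moved to a substrate that also offers C-acylation. The ketene acetal must then be generated next to an enol ester that strong base cleaves or rearranges. An acyloxy group activates a diene far less than a silyloxy group, and an alkynoate with a β-alkyl chain is a slow dienophile, so a fragile diene would need long heating.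
- Comparison: it is no shorter, since ring A is made much as in the chosen route and the diene adds steps. In place of the neutral end game, the chosen route offers two bench-stable aromatic partners, each four steps from a catalogue compound, and a bond formation at sterically open atoms.

Alternative 2: Ring A is cut at C1–C2 and C5–C6 and is grown on an alkynoic ester of ring B.
- Pieces: the diene A4 (1,1-bis(trimethylsilyloxy)-3-methoxybuta-1,3-diene) and the aryl ynoate A5 (tert-butyl 4-(hex-2-ynoyloxy)-2-methoxy-6-pentylbenzoate).
- Forward key step: a [4+2] cycloaddition in which the bis(silyloxy) carbon of A4 becomes ring A C2 and its methylene terminus becomes C5. Loss of one silyloxy group aromatizes the ring and work-up frees the C2 hydroxyl, giving A6 (tert-butyl 4-[(2-hydroxy-4-methoxy-6-propylbenzoyl)oxy]-2-methoxy-6-pentylbenzoate).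
- For: the depside ester is made by acylating a phenol with an unhindered alkynoic acid, so on the esterification itself this alternative is stronger. The ring A hydroxyl emerges free, so ring A needs no protecting group and only the tert-butyl ester remains to be removed.
- Against: A5 requires ring B with a free C4 hydroxyl and a methylated C2 oxygen, a differentiation the chosen route never has to make. A4 is a moisture-sensitive, strongly nucleophilic ketene acetal and the aryl ester of A5 is a good acyl donor, so acyl transfer to the diene (which would cut the depside link) and conjugate addition compete with cycloaddition. The β-propyl group further slows the dienophile.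
- Comparison: the chosen route keeps both rings as intact arenes from commercial materials and never exposes the aryl ester to a carbon nucleophile. The price is one protecting group on ring A.

Alternative 3: The depside acyl carbon–oxygen bond and the ring A C1–C6 bond are cut together, reducing ring A to a linear polyketide.
- Pieces: the diketo-dioxinone A7 (6-(2,4-dioxoheptyl)-2,2-dimethyl-4H-1,3-dioxin-4-one) and the ring B phenol A8 (benzyl 4-hydroxy-2-methoxy-6-pentylbenzoate).
- Forward key step: heating brings about cycloreversion of A7, and the oxygen of A8 adds to the ketene carbon so exposed. Base then closes chain C2 onto the C7 ketone by aldol condensation, and dehydration gives aromatic ring A in A9 (benzyl 4-[(2,4-dihydroxy-6-propylbenzoyl)oxy]-2-methoxy-6-pentylbenzoate).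
- For: the hindered-ester problem disappears, because the ester forms by addition to an unhindered ketene before ring A exists. That is stronger than any coupling of a preformed 2,6-disubstituted acid, the chosen one included. Ring A and the ester are made in one pot, and the end game is a neutral hydrogenolysis.
- Against: A9 has both ring A oxygens free, so a selective C4 O-methylation must be run on the complete depside with a base that can also cleave the aryl ester or methylate the C2 oxygen. Phenols trap acylketenes less well than aliphatic alcohols, and the aryl β-keto ester so formed can revert or be cleaved during the base-mediated aromatization. A7 is a sensitive polycarbonyl that needs several steps, and A8 again needs ring B with its oxygens told apart.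
- Comparison: step counts are similar. The chosen route fixes both methylation patterns on monocyclic intermediates, where the selective methylation of 3 is straightforward, and no base meets the depside after it is formed.

Key step: step 9

## Route

Step 1
Reactants: 1 5-propylbenzene-1,3-diol (5-propylresorcinol)
Product: 3 2,4-dihydroxy-6-propylbenzaldehyde, via the aryl iminium chloride 2 (not isolated)
Conditions: POCl3, DMF, 0 °C → rt; then H2O, 50 °C
Reagents that add atoms: N,N-dimethylformamide CN(C)C=O; water O
Why: Vilsmeier–Haack formylation; the chloroiminium ion should attack the ring carbon ortho to one hydroxyl and para to the other (the future ring A C1), as is usual for 5-alkylresorcinols, in preference to the carbon between the two hydroxyls. Warm aqueous work-up hydrolyses iminium salt 2 and any formate esters to the aldehyde.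

Step 2
Reactants: 3 2,4-dihydroxy-6-propylbenzaldehyde
Product: 4 2-hydroxy-4-methoxy-6-propylbenzaldehyde
Conditions: MeI (1.05 equiv), K2CO3 (1.0 equiv), acetone, rt
Reagents that add atoms: iodomethane CI
Why: Williamson etherification; the C4 hydroxyl, para to the formyl group, is the more acidic and is free, whereas the C2 hydroxyl is tied up in a hydrogen bond to the aldehyde oxygen, so one equivalent of base and electrophile should methylate the C4 oxygen only.

Step 3
Reactants: 4 2-hydroxy-4-methoxy-6-propylbenzaldehyde
Product: 5 4-methoxy-2-(methoxymethoxy)-6-propylbenzaldehyde
Conditions: MOMCl, i-Pr2NEt, CH2Cl2, 0 °C → rt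
Reagents that add atoms: chloromethyl methyl ether COCCl
Why: O-alkylation of the phenol with the α-chloro ether (Williamson type). The resulting acetal ether is stable to the oxidation and to the basic, oxidative copper step that follow, and is removed by acid at the end.

Step 4
Reactants: 5 4-methoxy-2-(methoxymethoxy)-6-propylbenzaldehyde
Product: 6 4-methoxy-2-(methoxymethoxy)-6-propylbenzoic acid
Conditions: NaClO2, NaH2PO4, 2-methylbut-2-ene (excess), t-BuOH/H2O, 0 °C → rt
Reagents that add atoms: sodium chlorite [Na+].[O-]Cl=O
Why: Pinnick oxidation; the chlorite adduct of the aldehyde fragments to the acid and hypochlorous acid, which the alkene removes before it can chlorinate the electron-rich ring. The phosphate buffer is mild enough to leave the acetal ether intact.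

Step 5
Reactants: 7 2-methoxy-6-methylbenzoic acid; 8 1-bromobutane
Product: 10 2-methoxy-6-pentylbenzoic acid, via the dilithiated acid 9 (not isolated)
Conditions: LiN(i-Pr)2 (2.2 equiv), THF, −78 → 0 °C; then 8, −78 °C → rt; aq. HCl work-up
Reagents that add atoms: none
Why: Lateral (benzylic) lithiation; the first equivalent of amide gives the carboxylate and the second removes a proton from the ortho methyl group, whose anion is stabilised by the neighbouring carboxylate. The benzylic carbon of dianion 9 is far more nucleophilic than the carboxylate and should be alkylated by the primary bromide in an SN2 reaction, turning methyl into pentyl.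

Step 6
Reactants: 10 2-methoxy-6-pentylbenzoic acid
Product: 11 tert-butyl 2-methoxy-6-pentylbenzoate
Conditions: t-BuOC(=NH)CCl3 (2 equiv), BF3·OEt2 (cat.), CH2Cl2/cyclohexane, rt
Reagents that add atoms: tert-butyl 2,2,2-trichloroacetimidate CC(C)(C)OC(=N)C(Cl)(Cl)Cl
Why: Acid-catalysed O-alkylation of the carboxylic acid by the trichloroacetimidate, which hands a tert-butyl cation equivalent to the carboxyl oxygen. The carbonyl carbon is not attacked, so the two ortho substituents do not slow the esterification.

Step 7
Reactants: 11 tert-butyl 2-methoxy-6-pentylbenzoate; 12 bis(pinacolato)diboron
Product: 13 tert-butyl 2-methoxy-6-pentyl-4-(4,4,5,5-tetramethyl-1,3,2-dioxaborolan-2-yl)benzoate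
Conditions: [Ir(OMe)(cod)]2 (1.5 mol %), 4,4′-di-tert-butyl-2,2′-bipyridine (3 mol %), THF, 80 °C
Reagents that add atoms: none
Why: Iridium-catalysed aromatic C–H borylation (Ishiyama–Miyaura–Hartwig type), which is governed by sterics: the tris(boryl) complex of trivalent iridium avoids C–H bonds next to a substituent, and in 11 only C4–H, meta to both the methoxy and the pentyl group, has none. The ester has no ortho hydrogen to direct to, and alkyl C–H bonds are not touched with this ligand.

Step 8
Reactants: 13 tert-butyl 2-methoxy-6-pentyl-4-(4,4,5,5-tetramethyl-1,3,2-dioxaborolan-2-yl)benzoate
Product: 14 [4-(tert-butoxycarbonyl)-3-methoxy-5-pentylphenyl]boronic acid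
Conditions: NaIO4 (3 equiv), NH4OAc (3 equiv), acetone/H2O (1:1), rt
Reagents that add atoms: water O
Why: Hydrolysis of the boronic ester is an equilibrium that periodate drives to the free boronic acid by glycol cleavage of the released diol. The ammonium acetate buffer keeps the medium near neutral, so the tert-butyl ester should survive.

Step 9
Reactants: 6 4-methoxy-2-(methoxymethoxy)-6-propylbenzoic acid; 14 [4-(tert-butoxycarbonyl)-3-methoxy-5-pentylphenyl]boronic acid (2 equiv)
Product: 15 tert-butyl 2-methoxy-4-{[4-methoxy-2-(methoxymethoxy)-6-propylbenzoyl]oxy}-6-pentylbenzoate
Conditions: Cu(OTf)2 (0.4 equiv), pyridine (2 equiv), 4 Å molecular sieves, EtOAc, 60 °C, dry air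
Reagents that add atoms: none
Why: This is a Chan–Lam oxidative coupling, the closest known reaction type being the copper-mediated esterification of benzoic acids with arylboronic acids under air. Pyridine deprotonates 6 and the carboxylate binds divalent copper; as triflate does not compete for the metal, the only carboxylate on copper is that of 6. The aryl group of 14 then passes from boron to copper, oxidation by a second divalent copper or by oxygen gives a trivalent aryl copper carboxylate, and C–O reductive elimination joins the carboxylate oxygen to ring B C4, after which air returns the monovalent copper to the divalent state. No ring closes and no stereocentre forms. The step needs chemoselectivity for carboxylate O-arylation over arylation of other oxygen nucleophiles, protodeboronation and biaryl formation: the ring A C2 oxygen is capped as its methoxymethyl ether so that the carboxylate is the only O–H partner, the sieves remove the water that would turn 14 into a phenol and then a diaryl ether, and the excess of 14 covers what is lost to deboronation and homocoupling. Both reacting atoms are sterically open, since the carboxylate oxygen lies outside the C2 and C6 substituents of ring A and the boron-bearing C4 of ring B has hydrogen at both ortho positions. The amine also buffers the acid set free from the triflate salt, which protects the methoxymethyl ether and the tert-butyl ester.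

Step 10
Reactants: 15 tert-butyl 2-methoxy-4-{[4-methoxy-2-(methoxymethoxy)-6-propylbenzoyl]oxy}-6-pentylbenzoate
Product: 16 4-[(2-hydroxy-4-methoxy-6-propylbenzoyl)oxy]-2-methoxy-6-pentylbenzoic acid
Conditions: TFA/CH2Cl2 (1:4), H2O (5 equiv), 0 °C → rt
Reagents that add atoms: none
Why: Acidolysis; protonation of the acetal releases the ring A phenol through a methoxymethyl cation that water traps, and the tert-butyl ester fragments by alkyl–oxygen cleavage to the ring B acid and isobutene. Neither event involves attack at a carbonyl carbon, so the depside ester, which tolerates anhydrous acid, should be kept; the reaction is run cold and short because the electron-rich ring B acid could otherwise lose carbon dioxide.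

## Compound list

1 | 5-propylbenzene-1,3-diol (5-propylresorcinol) | CCCc1cc(O)cc(O)c1 | starting material
2 | N-[(2,4-dihydroxy-6-propylphenyl)methylidene]-N-methylmethanaminium chloride | CCCc1cc(O)cc(O)c1C=[N+](C)C.[Cl-] | intermediate
3 | 2,4-dihydroxy-6-propylbenzaldehyde | CCCc1cc(O)cc(O)c1C=O | intermediate
4 | 2-hydroxy-4-methoxy-6-propylbenzaldehyde | CCCc1cc(OC)cc(O)c1C=O | intermediate
5 | 4-methoxy-2-(methoxymethoxy)-6-propylbenzaldehyde | CCCc1cc(OC)cc(OCOC)c1C=O | intermediate
6 | 4-methoxy-2-(methoxymethoxy)-6-propylbenzoic acid | CCCc1cc(OC)cc(OCOC)c1C(=O)O | intermediate
7 | 2-methoxy-6-methylbenzoic acid | Cc1cccc(OC)c1C(=O)O | starting material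
8 | 1-bromobutane | CCCCBr | starting material
9 | lithium 2-(lithiomethyl)-6-methoxybenzoate | [Li]Cc1cccc(OC)c1C(=O)O[Li] | intermediate
10 | 2-methoxy-6-pentylbenzoic acid | CCCCCc1cccc(OC)c1C(=O)O | intermediate
11 | tert-butyl 2-methoxy-6-pentylbenzoate | CCCCCc1cccc(OC)c1C(=O)OC(C)(C)C | intermediate
12 | bis(pinacolato)diboron | CC1(C)OB(OC1(C)C)B1OC(C)(C)C(C)(C)O1 | starting material
13 | tert-butyl 2-methoxy-6-pentyl-4-(4,4,5,5-tetramethyl-1,3,2-dioxaborolan-2-yl)benzoate | CCCCCc1cc(B2OC(C)(C)C(C)(C)O2)cc(OC)c1C(=O)OC(C)(C)C | intermediate
14 | [4-(tert-butoxycarbonyl)-3-methoxy-5-pentylphenyl]boronic acid | CCCCCc1cc(B(O)O)cc(OC)c1C(=O)OC(C)(C)C | intermediate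
15 | tert-butyl 2-methoxy-4-{[4-methoxy-2-(methoxymethoxy)-6-propylbenzoyl]oxy}-6-pentylbenzoate | CCCCCc1cc(OC(=O)c2c(OCOC)cc(OC)cc2CCC)cc(OC)c1C(=O)OC(C)(C)C | intermediate
16 | 4-[(2-hydroxy-4-methoxy-6-propylbenzoyl)oxy]-2-methoxy-6-pentylbenzoic acid | CCCCCc1cc(OC(=O)c2c(O)cc(OC)cc2CCC)cc(OC)c1C(=O)O | target

## Step count and least certain steps

Total step count: 10. Longest linear sequence: 6 steps (steps 1 to 4, 9 and 10 from compound 1; equally steps 5 to 10 from compound 7).

Step 9 (key step). The most likely failure is that copper consumes the boronic acid faster than it arylates the carboxylate: protodeboronation, oxidation of the C–B bond and homocoupling would use up 14 while acid 6 is returned. The twisted carboxylate of a 2,6-disubstituted acid is a weaker ligand than a simple benzoate, which would slow the productive pathway. A second risk is loss of the methoxymethyl group under Lewis acid if the amine buffer is insufficient, helped by the neighbouring carboxyl. The fallback sets out from 14 and 6 and rejoins the route at 15. Boronic acid 14 is oxidised at the C–B bond with aqueous H2O2 in THF to tert-butyl 4-hydroxy-2-methoxy-6-pentylbenzoate F1. This phenol is acylated with acid 6 by Steglich esterification (N,N′-dicyclohexylcarbodiimide, 4-dimethylaminopyridine, CH2Cl2, rt) to give 15. This swaps oxidative O-arylation for acyl transfer through an acylpyridinium ion, which is slower for so hindered an acid but is established chemistry for depsides.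

Step 10. Two processes could spoil the deprotection: Friedel–Crafts alkylation of the electron-rich ring A at C3 or C5 by the tert-butyl and methoxymethyl cations (or hydroxymethylation by the formaldehyde released), and acid-promoted loss of carbon dioxide from the freed ring B acid by ipso protonation. The fallback sets out from 15 and ends at 16; it replaces protic acidolysis by silyl transfer under amine buffer, so no strong Brønsted acid is present. Treatment of 15 with Me3SiOTf and 2,2′-bipyridyl in CH2Cl2 at 0 °C → rt should turn the aryl acetal into the aryl silyl ether and the tert-butyl ester into the silyl ester, with the tert-butyl group leaving as isobutene and the methoxymethyl group captured on the pyridine nitrogen. The product is trimethylsilyl 2-methoxy-4-({4-methoxy-6-propyl-2-[(trimethylsilyl)oxy]benzoyl}oxy)-6-pentylbenzoate F2, which is not isolated; aqueous work-up hydrolyses both silyl groups to give 16.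

Step 5. Dianion formation may be incomplete or may compete with ring metalation ortho to the methoxy group. The benzylic position may be alkylated twice, or the bromide may undergo elimination instead of substitution. The fallback sets out from 7 and rejoins at 11, reversing the order of the two ring B operations. Acid 7 is first esterified with tert-butyl 2,2,2-trichloroacetimidate (BF3·OEt2 cat., CH2Cl2/cyclohexane) to tert-butyl 2-methoxy-6-methylbenzoate F3. Its ortho methyl group is then deprotonated with LiN(i-Pr)2 in THF at −78 °C to an ester-stabilised benzylic anion, which is alkylated with 8 to give 11 directly. The bulky ester resists self-condensation and only one equivalent of base is needed.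

Step 8. The ester hydrolysis may stall at partial conversion, the C–B bond may be partly oxidised by the periodate, or the boronic acid may be hard to free from its anhydride forms on isolation. The fallback sets out from 13 and rejoins at 14 through a crystalline salt. Ester 13 is treated with KHF2 in MeOH/H2O to give potassium [4-(tert-butoxycarbonyl)-3-methoxy-5-pentylphenyl]trifluoroborate F4, which is purified by crystallisation. The salt is then hydrolysed to 14 with silica gel in water at rt, conditions the tert-butyl ester tolerates.

## Further compounds

F1 | step 9 | tert-butyl 4-hydroxy-2-methoxy-6-pentylbenzoate | CCCCCc1cc(O)cc(OC)c1C(=O)OC(C)(C)C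
F2 | step 10 | trimethylsilyl 2-methoxy-4-({4-methoxy-6-propyl-2-[(trimethylsilyl)oxy]benzoyl}oxy)-6-pentylbenzoate | CCCCCc1cc(OC(=O)c2c(O[Si](C)(C)C)cc(OC)cc2CCC)cc(OC)c1C(=O)O[Si](C)(C)C
F3 | step 5 | tert-butyl 2-methoxy-6-methylbenzoate | Cc1cccc(OC)c1C(=O)OC(C)(C)C
F4 | step 8 | potassium [4-(tert-butoxycarbonyl)-3-methoxy-5-pentylphenyl]trifluoroborate | CCCCCc1cc([B-](F)(F)F)cc(OC)c1C(=O)OC(C)(C)C.[K+]
A1 | alternative 1 | 4,4-dimethoxybuta-1,3-dien-2-yl 2-(benzyloxy)-4-methoxy-6-propylbenzoate | CCCc1cc(OC)cc(OCc2ccccc2)c1C(=O)OC(=C)C=C(OC)OC
A2 | alternative 1 | benzyl oct-2-ynoate | CCCCCC#CC(=O)OCc1ccccc1
A3 | alternative 1 | benzyl 4-{[2-(benzyloxy)-4-methoxy-6-propylbenzoyl]oxy}-2-methoxy-6-pentylbenzoate | CCCCCc1cc(OC(=O)c2c(OCc3ccccc3)cc(OC)cc2CCC)cc(OC)c1C(=O)OCc1ccccc1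
A4 | alternative 2 | 1,1-bis(trimethylsilyloxy)-3-methoxybuta-1,3-diene | C=C(OC)C=C(O[Si](C)(C)C)O[Si](C)(C)C
A5 | alternative 2 | tert-butyl 4-(hex-2-ynoyloxy)-2-methoxy-6-pentylbenzoate | CCCCCc1cc(OC(=O)C#CCCC)cc(OC)c1C(=O)OC(C)(C)C
A6 | alternative 2 | tert-butyl 4-[(2-hydroxy-4-methoxy-6-propylbenzoyl)oxy]-2-methoxy-6-pentylbenzoate | CCCCCc1cc(OC(=O)c2c(O)cc(OC)cc2CCC)cc(OC)c1C(=O)OC(C)(C)C
A7 | alternative 3 | 6-(2,4-dioxoheptyl)-2,2-dimethyl-4H-1,3-dioxin-4-one | CCCC(=O)CC(=O)CC1=CC(=O)OC(C)(C)O1
A8 | alternative 3 | benzyl 4-hydroxy-2-methoxy-6-pentylbenzoate | CCCCCc1cc(O)cc(OC)c1C(=O)OCc1ccccc1
A9 | alternative 3 | benzyl 4-[(2,4-dihydroxy-6-propylbenzoyl)oxy]-2-methoxy-6-pentylbenzoate | CCCCCc1cc(OC(=O)c2c(O)cc(O)cc2CCC)cc(OC)c1C(=O)OCc1ccccc1
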